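The head group of the target (pyrrole N1, C2 to C5, and the formyl carbon and oxygen) contains exactly the atoms of a pyridine N-oxide ring. The pyrrole is therefore traced back, through its N1–C2 bond, to a 2-alkylpyridine 1-oxide that already carries the whole (10Z,13Z,16Z)-nonadecatrienyl chain. Light should move oxygen from nitrogen to the unsubstituted pyridine carbon C6, expel C6 as the aldehyde and join nitrogen to pyridine C5. This one isomerisation builds the 2-formylpyrrole with no protecting group and no redox step. The precursor is made by joining the methyl carbon of 2-picoline N-oxide to linolenyl bromide, which supplies all three Z-alkenes.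

Key step: step 3

Remark: linolenyl alcohol of high Z,Z,Z purity and 2-picoline N-oxide are taken as commercial; because CuSO4 and the lipophilic N-oxide must share one phase, aqueous methanol is assumed as the photolysis medium.

Step 1
Reactants: 1 linolenyl alcohol, (9Z,12Z,15Z)-octadeca-9,12,15-trien-1-ol
Product: 2 linolenyl bromide, (3Z,6Z,9Z)-18-bromooctadeca-3,6,9-triene
Conditions: CBr4 (1.2 equiv), PPh3 (1.25 equiv), CH2Cl2, 0 °C to rt, Ar, dark; pentane trituration, SiO2 plug
Reagents that add atoms: carbon tetrabromide, BrC(Br)(Br)Br
Why: In this Appel reaction the primary alcohol is activated as an alkoxyphosphonium ion and displaced by bromide in an SN2 step under neutral conditions, so the skipped Z,Z,Z-triene should be neither isomerised nor attacked.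

Step 2
Reactants: 3 2-picoline N-oxide (2-methylpyridine 1-oxide); 2 linolenyl bromide
Product: 5 2-[(10Z,13Z,16Z)-nonadeca-10,13,16-trien-1-yl]pyridine 1-oxide, via (1-oxidopyridin-2-yl)methyllithium 4 (not isolated)
Conditions: 3 (1.4 equiv, dried azeotropically), LiN(CHMe2)2 (LDA, 1.3 equiv), THF, −78 °C; then 2 (1.0 equiv), −78 → −20 °C; aq. NH4Cl
Reagents that add atoms: none
Why: In this lateral lithiation and alkylation the C2 methyl group, acidified by the N-oxide, is deprotonated by the hindered amide to the delocalised, oxygen-chelated carbanion 4, which should displace bromide from the unhindered primary carbon of 2 by SN2; because the N-oxide is in place before the C–C bond is made, the triene never meets a peracid, and the slight deficit of base leaves no free amide to attack the bromide.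

Step 3
Reactants: 5 2-[(10Z,13Z,16Z)-nonadeca-10,13,16-trien-1-yl]pyridine 1-oxide
Product: 9 Mycalazal 20 [5-((10Z,13Z,16Z)-nonadeca-10,13,16-trien-1-yl)-1H-pyrrole-2-carbaldehyde], via bicyclic oxaziridine 6 (not isolated), via 1,2-oxazepine 7 (not isolated), via 2-formyl-2H-pyrrole 8 (not isolated)
Conditions: hν (254 nm, low-pressure Hg lamp, quartz), CuSO4·5H2O (2 equiv), degassed peroxide-free MeOH/H2O (4:1), 5 mM, 15 °C, Ar, to partial conversion; aq. Na2EDTA wash; SiO2 (recover 5)
Reagents that add atoms: none
Why: Excitation of the N-oxide chromophore of 5 should bond oxygen to the unsubstituted C6 to give oxaziridine 6, which opens by a six-electron electrocyclic ring expansion to 1,2-oxazepine 7; cleavage of the weak N–O bond of 7 then turns the former C6 into the aldehyde carbon while nitrogen bonds to the former C5, giving 2H-pyrrole 8, which aromatises to 9 by a proton shift. The closest known reaction type is the photochemical ring contraction of pyridine N-oxides to pyrrole-2-carbaldehydes run with CuSO4, in which divalent copper is believed to bind the ring-opened N,O-intermediate and to steer it to the pyrrole and away from deoxygenation. The pyrrole ring is closed by N1–C5 bond formation (pyridine numbering), a formal 1,3-shift of nitrogen from oxygen to carbon within 7, so the five-membered ring arises by contraction of a ring (six to seven to five) and not by cyclisation of an open chain. No stereocentre is created, because the sp3 carbon of 8 becomes sp2 on tautomerisation. The step needs oxygen to migrate to C6 and not to the alkyl-bearing C2, which would end in a 2-acylpyrrole; the C2 chain hinders bridging at its own carbon, simple 2-methylpyridine N-oxides are known to rearrange in this sense, and the oxazepine formed through C6 has the alkyl group and no hydrogen on its C=N carbon, so it cannot fragment to an open-chain nitrile. It also needs the three Z-alkenes left alone, which the substrate and conditions should secure: isolated C=C bonds are transparent at 254 nm, the solution is dilute and free of oxygen, and irradiation is stopped at partial conversion so that 9, which absorbs at longer wavelength, is not photolysed.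

Compound list
1 | linolenyl alcohol, (9Z,12Z,15Z)-octadeca-9,12,15-trien-1-ol | CC/C=C\C/C=C\C/C=C\CCCCCCCCO | starting material
2 | linolenyl bromide, (3Z,6Z,9Z)-18-bromooctadeca-3,6,9-triene | CC/C=C\C/C=C\C/C=C\CCCCCCCCBr | intermediate
3 | 2-picoline N-oxide, 2-methylpyridine 1-oxide | Cc1cccc[n+]1[O-] | starting material
4 | (1-oxidopyridin-1-ium-2-yl)methyllithium | [Li]Cc1cccc[n+]1[O-] | intermediate
5 | 2-[(10Z,13Z,16Z)-nonadeca-10,13,16-trien-1-yl]pyridine 1-oxide | CC/C=C\C/C=C\C/C=C\CCCCCCCCCc1cccc[n+]1[O-] | intermediate
6 | 2-[(10Z,13Z,16Z)-nonadeca-10,13,16-trien-1-yl]-7-oxa-1-azabicyclo[4.1.0]hepta-2,4-diene (racemic) | CC/C=C\C/C=C\C/C=C\CCCCCCCCCC1=CC=CC2ON12 | intermediate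
7 | 3-[(10Z,13Z,16Z)-nonadeca-10,13,16-trien-1-yl]-1,2-oxazepine | CC/C=C\C/C=C\C/C=C\CCCCCCCCCC1=NOC=CC=C1 | intermediate
8 | 5-[(10Z,13Z,16Z)-nonadeca-10,13,16-trien-1-yl]-2H-pyrrole-2-carbaldehyde (racemic) | CC/C=C\C/C=C\C/C=C\CCCCCCCCCC1=NC(C=O)C=C1 | intermediate
9 | Mycalazal 20, 5-[(10Z,13Z,16Z)-nonadeca-10,13,16-trien-1-yl]-1H-pyrrole-2-carbaldehyde | CC/C=C\C/C=C\C/C=C\CCCCCCCCCc1ccc(C=O)[nH]1 | target

Total step count: 3
Longest linear sequence: 3 steps (1 → 2 → 5 → 9)

Steps most likely to fail

Step 3, the photochemical ring contraction, carries the main risk. Oxygen may migrate to the alkyl-bearing C2 and not to C6, the excited N-oxide may lose its oxygen, and the bis-allylic positions of the triene may suffer oxygen-atom transfer or radical attack. Z-to-E isomerisation by energy transfer and secondary photolysis of the product are further risks. The fallback uses known chemistry and runs from 2 to 9. Bromide 2 is converted with Mg turnings in THF into (9Z,12Z,15Z)-octadeca-9,12,15-trien-1-ylmagnesium bromide F1. F1 is added at 0 °C to commercial 1H-pyrrole-2-carbaldehyde, whose NH has first been deprotonated with EtMgBr, to give racemic (10Z,13Z,16Z)-1-(1H-pyrrol-2-yl)nonadeca-10,13,16-trien-1-ol F2. NaBH4 in refluxing 2-propanol should reduce this pyrrolyl carbinol to 2-[(10Z,13Z,16Z)-nonadeca-10,13,16-trien-1-yl]-1H-pyrrole F3. Vilsmeier–Haack formylation (POCl3, DMF, 0 °C, then aqueous NaOAc) at the free α-position then rejoins the route at 9.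

Step 2, the lateral lithiation and alkylation, is next. Kinetic deprotonation may occur at ring C6 and not at the methyl group, the lithiated species may add to a second N-oxide ring, and the base may eliminate HBr from the bromide. The fallback runs from 2 to 5 and replaces the organolithium by a doubly stabilised enolate. Commercial ethyl 2-pyridylacetate is oxidised with mCPBA (CH2Cl2, 0 °C), before any alkene is present, to ethyl 2-(1-oxidopyridin-1-ium-2-yl)acetate F4. F4 is deprotonated with NaH in DMF at 0 °C and alkylated with 2 to give racemic ethyl (11Z,14Z,17Z)-2-(1-oxidopyridin-1-ium-2-yl)icosa-11,14,17-trienoate F5. LiOH in THF/H2O gives (11Z,14Z,17Z)-2-(1-oxidopyridin-1-ium-2-yl)icosa-11,14,17-trienoic acid F6. On acidification to about pH 4 and gentle warming F6 should lose CO2, as 2-pyridylacetic acids do, and rejoin the route at 5.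

Step 1, the Appel bromination, is the least risky. Adventitious HBr may isomerise or add to the skipped triene, and phosphine oxide and bromoform may be hard to remove from a non-polar, air-sensitive oil. The fallback runs from 1 to 2 without any phosphorus reagent. MsCl and Et3N in CH2Cl2 at 0 °C give (9Z,12Z,15Z)-octadeca-9,12,15-trien-1-yl methanesulfonate F7, and LiBr in acetone at 50 °C displaces the sulfonate by SN2 to return at 2.

Further compounds
F1 | step 3 | (9Z,12Z,15Z)-octadeca-9,12,15-trien-1-ylmagnesium bromide | CC/C=C\C/C=C\C/C=C\CCCCCCCC[Mg]Br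
F2 | step 3 | (10Z,13Z,16Z)-1-(1H-pyrrol-2-yl)nonadeca-10,13,16-trien-1-ol (racemic) | CC/C=C\C/C=C\C/C=C\CCCCCCCCC(O)c1ccc[nH]1
F3 | step 3 | 2-[(10Z,13Z,16Z)-nonadeca-10,13,16-trien-1-yl]-1H-pyrrole | CC/C=C\C/C=C\C/C=C\CCCCCCCCCc1ccc[nH]1
F4 | step 2 | ethyl 2-(1-oxidopyridin-1-ium-2-yl)acetate | CCOC(=O)Cc1cccc[n+]1[O-]
F5 | step 2 | ethyl (11Z,14Z,17Z)-2-(1-oxidopyridin-1-ium-2-yl)icosa-11,14,17-trienoate (racemic) | CC/C=C\C/C=C\C/C=C\CCCCCCCCC(C(=O)OCC)c1cccc[n+]1[O-]
F6 | step 2 | (11Z,14Z,17Z)-2-(1-oxidopyridin-1-ium-2-yl)icosa-11,14,17-trienoic acid (racemic) | CC/C=C\C/C=C\C/C=C\CCCCCCCCC(C(=O)O)c1cccc[n+]1[O-]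
F7 | step 1 | (9Z,12Z,15Z)-octadeca-9,12,15-trien-1-yl methanesulfonate | CC/C=C\C/C=C\C/C=C\CCCCCCCCOS(C)(=O)=O
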